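A one-step world has no forks: what reacts is product, so conversion tells the yield. The ochre run, which is the flask asked about followed so far, had forks.

- ochre: starting material 1.5 M; reagent 1.5 M; capture agent 0.45 M; the very flask that is asked about, followed so far
- flask: starting material 1.5 M; reagent 1.50 M; capture agent 0.450 M; time 12 d

- ochre (time / d: starting material / %, target / %, trapped intermediate / %): 0.250: 3.8, 3.1, 1.7; 0.417: 1.1, 5.7, 5.0; 0.625: 0, 7.4, 5.4; 1.04: 0.8, 8.1, 7.4; 1.67: 0, 9.7, 7.6; 2.50: 0, 10.8, 9.2; 4.00: 0, 10.3, 8.1

(scatter of a reading: 0.5 percentage points)

- the reaction counts as stopped when no species that holds the starting material changes by six tenths of a point or more over the second half of the time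

- at 12 d, what has stopped the reaction, if anything has (the reagent has run out first / all of the starting material has reacted / forward and back rates have come level / it is still moving)
- conversion of starting material at 12 d
- amount of target at 12 d, in percent of the starting material charged
- amount of trapped intermediate at 12 d, in percent of the starting material charged

In that flask the starting material read 0% at 4.00 d, and target went from 10.8% to 10.3% after 2.50 d, so I took the reaction as stopped by loss of starting material. I followed one molecule to the fork between target and trapped intermediate and folded the two late pairs of readings into one number, the capture odds, trapped intermediate made per target made (a selectivity factor):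

odds = y(trapped intermediate) / y(target) = 0.820

Earlier pairs gave 0.730 at 0.625 d and 0.914 at 1.04 d, so I took 0.820 as a reading of the split over the run so far, not as a constant. That number did not give the amount, which took a second reading: the mean sum of the two, s, the part that reached the fork.

s = 19.2%, with 80.8% unseen
y(target) = s / (1 + odds) = 10.6%
y(trapped intermediate) = s · odds / (1 + odds) = 8.65%

The forecast gave all of the starting material has reacted, conversion 100%, target 10.7% and trapped intermediate 8.8%, a little above my two yields, holding that “the feed appears exhausted”.

At 12 d the flask gave: all of the starting material has reacted, conversion 100%, target 10.4%, trapped intermediate 8.73%, so odds of 0.839.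

    starting material + reagent → open intermediate (k = 3.80 × 10⁻⁵ /M/s)
    open intermediate → target (k = 1.40 × 10⁻⁵ /s)
    2 starting material → self-condensation product (k = 2.50 × 10⁻⁴ /M/s)
    open intermediate + capture agent → trapped intermediate (k = 3.10 × 10⁻⁵ /M/s)
    reagent → decomposition product (k = 1.00 × 10⁻⁷ /s)

In the scheme the odds go with c(capture agent), so I carried them to the neighbouring flask with 1.1 M of capture agent. Its self-condensation product stood at 80.9%, as in the flask, so I held s:

odds = 0.820 · 1.1 M / 0.450 M = 2.00
y(trapped intermediate) = 12.8%, y(target) = 6.39%

That neighbouring flask gave odds of 2.20, above my figure, with 13.1% of trapped intermediate and 5.95% of target.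

The earlier runs and the new flask come from a simulation on assumed constants, noise included.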